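## Retrosynthetic overview
1. 26 comes from decarboxylative saponification of the C6 methyl ester 23. The ester is kept to the end as a blocking and chelating group.
2. The C8 prenyl group comes from a para-Claisen–Cope shift of the 5-O-prenyl ether 20, where both ortho carbons are blocked and C8 is the only free ring position.
3. The pyran ring (formed second) comes from an aldol-type condensation of resorcylate 13 with prenal, then oxa-6π closure on the non-chelated 4-OH.
4. The resorcylate ring (formed first) comes from the key Michael addition of dimethyl malonate to enone 7, Claisen (Dieckmann) closure in the same pot, then bromine aromatisation.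
5. Enone 7 comes from a Wittig reaction on 3-[4-(benzyloxy)phenyl]propanal, made from methyl 3-(4-hydroxyphenyl)propanoate. The phenol ring is bought.

Assumption: the target SMILES has no stereocentre and no E/Z-stereogenic double bond, so the compound is achiral and exists as one form. No asymmetric step is needed. The stereocentres in 9, 10, 11, 21 and 22 are racemic and are erased later in the route.

## Route

Step 1
Reactants: 1 methyl 3-(4-hydroxyphenyl)propanoate; 2 benzyl bromide
Product: 3 methyl 3-[4-(benzyloxy)phenyl]propanoate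
Conditions: K2CO3, acetone, reflux
Reagents that add atoms: benzyl bromide, BrCc1ccccc1
Why: Williamson ether synthesis on the only acidic OH gives a phenol protecting group that survives hydride, methoxide and HBr.

Step 2
Reactants: 3 methyl 3-[4-(benzyloxy)phenyl]propanoate
Product: 4 3-[4-(benzyloxy)phenyl]propan-1-ol
Conditions: LiAlH4, THF, 0 °C to rt; Fieser work-up
Reagents that add atoms: none
Why: Full hydride reduction of the ester avoids the over-reduction risk of a partial DIBAL-H reduction, and the benzyl ether is inert.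

Step 3
Reactants: 4 3-[4-(benzyloxy)phenyl]propan-1-ol
Product: 5 3-[4-(benzyloxy)phenyl]propanal
Conditions: TEMPO (10 mol %), PhI(OAc)2, CH2Cl2, rt
Reagents that add atoms: none
Why: Oxoammonium (TEMPO/BAIB) oxidation of a primary alcohol stops cleanly at the aldehyde.

Step 4
Reactants: 5 3-[4-(benzyloxy)phenyl]propanal; 6 1-(triphenylphosphoranylidene)propan-2-one
Product: 7 (E)-6-[4-(benzyloxy)phenyl]hex-3-en-2-one
Conditions: CH2Cl2, reflux
Reagents that add atoms: 1-(triphenylphosphoranylidene)propan-2-one, CC(=O)C=P(c1ccccc1)(c1ccccc1)c1ccccc1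
Why: The Wittig reaction of a stabilised ylide with an aliphatic aldehyde gives the E-enone without the self-condensation that a crossed aldol with acetone would risk.

Step 5 (key step)
Reactants: 7 (E)-6-[4-(benzyloxy)phenyl]hex-3-en-2-one; 8 dimethyl malonate
Product: 10 methyl 6-{2-[4-(benzyloxy)phenyl]ethyl}-2-hydroxy-4-oxocyclohex-2-ene-1-carboxylate, via Michael adduct 9 (not isolated)
Conditions: NaOMe (1.1 equiv), MeOH, reflux; then aq HCl
Reagents that add atoms: dimethyl malonate, COC(=O)CC(=O)OC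
Why: Intermolecular Michael addition of the malonate anion to the enone is followed by an intramolecular Claisen (Dieckmann) condensation of the methyl ketone enolate on one ester, driven by the stabilised 1,3-dione enolate, and the two racemic stereocentres disappear in step 6.

Step 6
Reactants: 10 methyl 6-{2-[4-(benzyloxy)phenyl]ethyl}-2-hydroxy-4-oxocyclohex-2-ene-1-carboxylate
Product: 12 methyl 6-{2-[4-(benzyloxy)phenyl]ethyl}-2,4-dihydroxybenzoate, via bromodione 11 (not isolated)
Conditions: Br2 (1.0 equiv), DMF, 0 °C to rt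
Reagents that add atoms: none
Why: In this oxidative aromatisation the enolised 1,3-dione is brominated far faster than the aryl ether ring, and the bromide loses HBr and tautomerises to the resorcylate, the ester surviving because the mixture is not heated.

Step 7
Reactants: 12 methyl 6-{2-[4-(benzyloxy)phenyl]ethyl}-2,4-dihydroxybenzoate
Product: 13 methyl 2,4-dihydroxy-6-[2-(4-hydroxyphenyl)ethyl]benzoate
Conditions: H2 (1 atm), 10 % Pd/C, EtOAc–MeOH, rt
Reagents that add atoms: none
Why: Catalytic hydrogenolysis removes the benzyl ether at the last point where the molecule holds no alkene.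

Step 8
Reactants: 13 methyl 2,4-dihydroxy-6-[2-(4-hydroxyphenyl)ethyl]benzoate; 14 3-methylbut-2-enal (prenal)
Product: 16 methyl 5-hydroxy-7-[2-(4-hydroxyphenyl)ethyl]-2,2-dimethyl-2H-chromene-6-carboxylate, via ortho-quinone methide 15 (not isolated)
Conditions: ethylenediammonium diacetate (20 mol %), xylene, reflux
Reagents that add atoms: 3-methylbut-2-enal, CC(C)=CC=O
Why: The carbon between the two hydroxyls adds to the iminium-activated aldehyde (aldol/Knoevenagel-type condensation), water is lost, and oxa-6π electrocyclisation closes on the 4-oxygen because the 2-OH stays hydrogen-bonded to the ester, while the monophenol ring is too weak a nucleophile to react.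

Step 9
Reactants: 16 methyl 5-hydroxy-7-[2-(4-hydroxyphenyl)ethyl]-2,2-dimethyl-2H-chromene-6-carboxylate; 17 chlorotriisopropylsilane
Product: 18 methyl 5-hydroxy-2,2-dimethyl-7-(2-{4-[(triisopropylsilyl)oxy]phenyl}ethyl)-2H-chromene-6-carboxylate
Conditions: TIPSCl (1.1 equiv), imidazole, DMF, 0 °C to rt
Reagents that add atoms: chlorotriisopropylsilane, CC(C)[Si](Cl)(C(C)C)C(C)C
Why: In this selective silyl ether formation the bulky chloride reacts only with the unhindered 4'-phenol, since the 5-OH is chelated to the ester and flanked on both sides.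

Step 10
Reactants: 18 methyl 5-hydroxy-2,2-dimethyl-7-(2-{4-[(triisopropylsilyl)oxy]phenyl}ethyl)-2H-chromene-6-carboxylate; 19 1-bromo-3-methylbut-2-ene (prenyl bromide)
Product: 20 methyl 2,2-dimethyl-5-[(3-methylbut-2-en-1-yl)oxy]-7-(2-{4-[(triisopropylsilyl)oxy]phenyl}ethyl)-2H-chromene-6-carboxylate
Conditions: K2CO3, dry acetone, reflux
Reagents that add atoms: 1-bromo-3-methylbut-2-ene, CC(C)=CCBr
Why: Williamson O-alkylation of the only remaining phenol with a reactive allylic bromide works even on a chelated OH, and the TIPS ether tolerates anhydrous carbonate.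

Step 11
Reactants: 20 methyl 2,2-dimethyl-5-[(3-methylbut-2-en-1-yl)oxy]-7-(2-{4-[(triisopropylsilyl)oxy]phenyl}ethyl)-2H-chromene-6-carboxylate
Product: 23 methyl 5-hydroxy-2,2-dimethyl-8-(3-methylbut-2-en-1-yl)-7-(2-{4-[(triisopropylsilyl)oxy]phenyl}ethyl)-2H-chromene-6-carboxylate, via ortho-dienone 21 (not isolated), via para-dienone 22 (not isolated)
Conditions: PhNEt2, 195 °C, Ar, sealed tube
Reagents that add atoms: none
Why: The aromatic Claisen rearrangement lands on a blocked ortho carbon, the dienone cannot enolise, and a Cope rearrangement carries the allyl unit on to C8, the only ring carbon bearing H, so the double inversion restores the linear prenyl group (para-Claisen–Cope).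

Step 12
Reactants: 23 methyl 5-hydroxy-2,2-dimethyl-8-(3-methylbut-2-en-1-yl)-7-(2-{4-[(triisopropylsilyl)oxy]phenyl}ethyl)-2H-chromene-6-carboxylate
Product: 26 7-[2-(4-hydroxyphenyl)ethyl]-2,2-dimethyl-8-(3-methylbut-2-en-1-yl)-2H-chromen-5-ol, via desilylated ester 24 (not isolated), via carboxylic acid 25 (not isolated)
Conditions: NaOH (10 equiv), MeOH–H2O, reflux, N2; then dil. HCl; toluene, 100 °C
Reagents that add atoms: none
Why: Hot alkali cleaves the aryl silyl ether and saponifies the ester, and the resulting electron-rich ortho-hydroxybenzoic acid loses CO2 by ipso-protonation (decarboxylative saponification), conditions under which the prenyl and chromene double bonds are inert.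

## Compound list
1 | methyl 3-(4-hydroxyphenyl)propanoate | COC(=O)CCc1ccc(O)cc1 | starting material
2 | benzyl bromide | BrCc1ccccc1 | starting material
3 | methyl 3-[4-(benzyloxy)phenyl]propanoate | COC(=O)CCc1ccc(OCc2ccccc2)cc1 | intermediate
4 | 3-[4-(benzyloxy)phenyl]propan-1-ol | OCCCc1ccc(OCc2ccccc2)cc1 | intermediate
5 | 3-[4-(benzyloxy)phenyl]propanal | O=CCCc1ccc(OCc2ccccc2)cc1 | intermediate
6 | 1-(triphenylphosphoranylidene)propan-2-one | CC(=O)C=P(c1ccccc1)(c1ccccc1)c1ccccc1 | starting material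
7 | (E)-6-[4-(benzyloxy)phenyl]hex-3-en-2-one | CC(=O)/C=C/CCc1ccc(OCc2ccccc2)cc1 | intermediate
8 | dimethyl malonate | COC(=O)CC(=O)OC | starting material
9 | dimethyl 2-{1-[4-(benzyloxy)phenyl]-5-oxohexan-3-yl}propanedioate (racemic) | COC(=O)C(C(=O)OC)C(CCc1ccc(OCc2ccccc2)cc1)CC(C)=O | intermediate (not isolated)
10 | methyl 6-{2-[4-(benzyloxy)phenyl]ethyl}-2-hydroxy-4-oxocyclohex-2-ene-1-carboxylate (racemic, diastereomer mixture) | COC(=O)C1C(O)=CC(=O)CC1CCc1ccc(OCc2ccccc2)cc1 | intermediate
11 | methyl 6-{2-[4-(benzyloxy)phenyl]ethyl}-3-bromo-2-hydroxy-4-oxocyclohex-2-ene-1-carboxylate (racemic) | COC(=O)C1C(O)=C(Br)C(=O)CC1CCc1ccc(OCc2ccccc2)cc1 | intermediate (not isolated)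
12 | methyl 6-{2-[4-(benzyloxy)phenyl]ethyl}-2,4-dihydroxybenzoate | COC(=O)c1c(O)cc(O)cc1CCc1ccc(OCc2ccccc2)cc1 | intermediate
13 | methyl 2,4-dihydroxy-6-[2-(4-hydroxyphenyl)ethyl]benzoate | COC(=O)c1c(O)cc(O)cc1CCc1ccc(O)cc1 | intermediate
14 | 3-methylbut-2-enal | CC(C)=CC=O | starting material
15 | methyl 2-hydroxy-6-[2-(4-hydroxyphenyl)ethyl]-3-(3-methylbut-2-en-1-ylidene)-4-oxocyclohexa-1,5-diene-1-carboxylate | COC(=O)C1=C(O)C(=CC=C(C)C)C(=O)C=C1CCc1ccc(O)cc1 | intermediate (not isolated)
16 | methyl 5-hydroxy-7-[2-(4-hydroxyphenyl)ethyl]-2,2-dimethyl-2H-chromene-6-carboxylate | COC(=O)c1c(O)c2C=CC(C)(C)Oc2cc1CCc1ccc(O)cc1 | intermediate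
17 | chlorotriisopropylsilane | CC(C)[Si](Cl)(C(C)C)C(C)C | starting material
18 | methyl 5-hydroxy-2,2-dimethyl-7-(2-{4-[(triisopropylsilyl)oxy]phenyl}ethyl)-2H-chromene-6-carboxylate | COC(=O)c1c(O)c2C=CC(C)(C)Oc2cc1CCc1ccc(O[Si](C(C)C)(C(C)C)C(C)C)cc1 | intermediate
19 | 1-bromo-3-methylbut-2-ene | CC(C)=CCBr | starting material
20 | methyl 2,2-dimethyl-5-[(3-methylbut-2-en-1-yl)oxy]-7-(2-{4-[(triisopropylsilyl)oxy]phenyl}ethyl)-2H-chromene-6-carboxylate | COC(=O)c1c(OCC=C(C)C)c2C=CC(C)(C)Oc2cc1CCc1ccc(O[Si](C(C)C)(C(C)C)C(C)C)cc1 | intermediate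
21 | methyl 2,2-dimethyl-6-(2-methylbut-3-en-2-yl)-5-oxo-7-(2-{4-[(triisopropylsilyl)oxy]phenyl}ethyl)-5,6-dihydro-2H-chromene-6-carboxylate (racemic) | COC(=O)C1(C(C)(C)C=C)C(=O)C2=C(OC(C)(C)C=C2)C=C1CCc1ccc(O[Si](C(C)C)(C(C)C)C(C)C)cc1 | intermediate (not isolated)
22 | methyl 2,2-dimethyl-8-(3-methylbut-2-en-1-yl)-5-oxo-7-(2-{4-[(triisopropylsilyl)oxy]phenyl}ethyl)-5,8-dihydro-2H-chromene-6-carboxylate (racemic) | COC(=O)C1=C(CCc2ccc(O[Si](C(C)C)(C(C)C)C(C)C)cc2)C(CC=C(C)C)C2=C(C=CC(C)(C)O2)C1=O | intermediate (not isolated)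
23 | methyl 5-hydroxy-2,2-dimethyl-8-(3-methylbut-2-en-1-yl)-7-(2-{4-[(triisopropylsilyl)oxy]phenyl}ethyl)-2H-chromene-6-carboxylate | COC(=O)c1c(O)c2C=CC(C)(C)Oc2c(CC=C(C)C)c1CCc1ccc(O[Si](C(C)C)(C(C)C)C(C)C)cc1 | intermediate
24 | methyl 5-hydroxy-7-[2-(4-hydroxyphenyl)ethyl]-2,2-dimethyl-8-(3-methylbut-2-en-1-yl)-2H-chromene-6-carboxylate | COC(=O)c1c(O)c2C=CC(C)(C)Oc2c(CC=C(C)C)c1CCc1ccc(O)cc1 | intermediate (not isolated)
25 | 5-hydroxy-7-[2-(4-hydroxyphenyl)ethyl]-2,2-dimethyl-8-(3-methylbut-2-en-1-yl)-2H-chromene-6-carboxylic acid | OC(=O)c1c(O)c2C=CC(C)(C)Oc2c(CC=C(C)C)c1CCc1ccc(O)cc1 | intermediate (not isolated)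
26 | 7-[2-(4-hydroxyphenyl)ethyl]-2,2-dimethyl-8-(3-methylbut-2-en-1-yl)-2H-chromen-5-ol (achiral) | CC(C)=CCc1c(CCc2ccc(O)cc2)cc(O)c2c1OC(C)(C)C=C2 | target

## Step count and risks
Total step count: 12. Longest linear sequence: 12 (fully linear from 1).

**Step 11, para-Claisen–Cope.** The risks are thermal loss of isoprene back to 18 and migration of the allyl unit into the pyran double bond. The fallback drops the sigmatropic plan and makes the C8–C bond by cross-coupling. It sets out from 18 and comes back at 23, so steps 10 and 11 drop out.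
- NIS (1.05 equiv, MeCN, 0 °C, dark) iodinates C8, which is the only unsubstituted carbon of the phenolic ring and sits para to the 5-OH. This gives methyl 5-hydroxy-8-iodo-2,2-dimethyl-7-(2-{4-[(triisopropylsilyl)oxy]phenyl}ethyl)-2H-chromene-6-carboxylate F1.
- Stille coupling with tributyl(3-methylbut-2-en-1-yl)stannane (Pd2(dba)3, AsPh3, LiCl, DMF, 80 °C) then gives 23.

**Step 12, decarboxylative saponification.** The ester carbonyl lies between a phenoxide and a side chain buttressed by the prenyl group, so acyl attack by hydroxide may stall. The fallback attacks the methyl carbon instead of the carbonyl. It sets out from 23 and comes back at 26.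
- LiI in 2,4,6-collidine at 150 °C cleaves the O–CH3 bond by SN2. Acidification then gives 5-hydroxy-2,2-dimethyl-8-(3-methylbut-2-en-1-yl)-7-(2-{4-[(triisopropylsilyl)oxy]phenyl}ethyl)-2H-chromene-6-carboxylic acid F2.
- Warming in toluene at 100 °C removes CO2 to give 2,2-dimethyl-8-(3-methylbut-2-en-1-yl)-7-(2-{4-[(triisopropylsilyl)oxy]phenyl}ethyl)-2H-chromen-5-ol F3.
- TBAF (THF, 0 °C) removes the silyl group and gives 26.

**Step 8, chromene annulation with prenal.** The risks are a low yield with the poorly soluble triol and attack at the other free ring carbon. The fallback forms the C–O bond first and the C–C bond by rearrangement. It sets out from 13 and comes back at 16.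
- With 1.0 equiv of DBU only the most acidic phenol (4-OH, para to the ester) is ionised. It is etherified with 3-chloro-3-methylbut-1-yne (CuCl2 cat., MeCN, 0 °C) to give methyl 2-hydroxy-6-[2-(4-hydroxyphenyl)ethyl]-4-[(2-methylbut-3-yn-2-yl)oxy]benzoate F4.
- Heating in xylene at 140 °C triggers the aryl propargyl ether Claisen rearrangement, a 1,5-H shift and oxa-6π closure. The shift goes to the carbon between the oxygens, which is favoured by the chelate and by the hindrance next to the side chain, and gives 16.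

Further compounds
F1 | step 11 | methyl 5-hydroxy-8-iodo-2,2-dimethyl-7-(2-{4-[(triisopropylsilyl)oxy]phenyl}ethyl)-2H-chromene-6-carboxylate | COC(=O)c1c(O)c2C=CC(C)(C)Oc2c(I)c1CCc1ccc(O[Si](C(C)C)(C(C)C)C(C)C)cc1
F2 | step 12 | 5-hydroxy-2,2-dimethyl-8-(3-methylbut-2-en-1-yl)-7-(2-{4-[(triisopropylsilyl)oxy]phenyl}ethyl)-2H-chromene-6-carboxylic acid | OC(=O)c1c(O)c2C=CC(C)(C)Oc2c(CC=C(C)C)c1CCc1ccc(O[Si](C(C)C)(C(C)C)C(C)C)cc1
F3 | step 12 | 2,2-dimethyl-8-(3-methylbut-2-en-1-yl)-7-(2-{4-[(triisopropylsilyl)oxy]phenyl}ethyl)-2H-chromen-5-ol | CC(C)=CCc1c(CCc2ccc(O[Si](C(C)C)(C(C)C)C(C)C)cc2)cc(O)c2c1OC(C)(C)C=C2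
F4 | step 8 | methyl 2-hydroxy-6-[2-(4-hydroxyphenyl)ethyl]-4-[(2-methylbut-3-yn-2-yl)oxy]benzoate | COC(=O)c1c(O)cc(OC(C)(C)C#C)cc1CCc1ccc(O)cc1
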